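**Plan**
- Retrosynthesis: remove the sixteen benzyl groups, then cut the three interflavan C4–C8 bonds one after another, so that all four units come from one monomer type, a tetra-O-benzyl flavan carrying oxygen on C3 and on C4.
- That monomer is cut across ring C at C2–C3 and C4–C4a, giving an O-aryl O-methyl acetal (from 3,5-bis(benzyloxy)phenol and 3,4-bis(benzyloxy)benzaldehyde) and 2,2-dimethyl-1,3-dioxole.
- Enabling feature: O1 of ring C lies between the aryl carbon C8a and the benzylic C2, so ionisation gives the cationic 2-oxadiene C4a=C8a–O1=C2; the electron-rich ortho carbon C4a of the phloroglucinol ring A then closes onto C4 (oxa-Povarov [4+2]).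
- The dioxole oxygen on C3 becomes the 3-OH; its oxygen on C4 is a temporary bond, removed by reduction in the terminal unit and used as the leaving group for the C4–C8 bonds of the three upper units.
- Forward: acetal, asymmetric [4+2] closing ring C, alcoholysis to the C4 electrophile, reduction of one part to the terminal unit, three Friedel–Crafts chain extensions (dimer, trimer, tetramer), hydrogenolysis.
- Stereochemistry: C2 and C3 of every unit come from the chiral-acid-controlled endo cycloaddition; each interflavan C4 is set by substrate control, anti to the C3 oxygen.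

Key step: step 4

Assumption: 2,2-dimethyl-1,3-dioxole (6) is treated as a purchasable specialty reagent (otherwise it would be made by the retro-Diels–Alder route from the ketalised anthracene–vinylene carbonate adduct); the sense of induction of the chiral acid in step 4 must be assigned in a first experiment, and the catalyst enantiomer that gives the 2R series is then used.

Step 1
Reactants: 1 3,4-bis(benzyloxy)benzaldehyde
Product: 2 1,2-bis(benzyloxy)-4-(dimethoxymethyl)benzene
Conditions: HC(OMe)3, p-TsOH·H2O (cat.), MeOH, rt; then Et3N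
Reagents that add atoms: trimethyl orthoformate COC(OC)OC
Why: Acid-catalysed acetalisation with the orthoformate as water scavenger should convert the electron-rich aldehyde cleanly, and no stereocentre is involved.

Step 2
Reactants: 2 1,2-bis(benzyloxy)-4-(dimethoxymethyl)benzene
Product: 3 1,2-bis(benzyloxy)-4-[chloro(methoxy)methyl]benzene (racemic α-chloro ether, used crude)
Conditions: AcCl (1.1 equiv), ZnBr2 (0.01 mol %), CH2Cl2, 0 °C to rt; volatiles removed, used at once
Reagents that add atoms: acetyl chloride CC(=O)Cl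
Why: Acyl chloride cleavage of a dimethyl acetal to a haloalkyl ether should exchange one methoxy group for chloride, because the aryl-stabilised oxocarbenium ion forms easily.

Step 3
Reactants: 3 1,2-bis(benzyloxy)-4-[chloro(methoxy)methyl]benzene; 4 3,5-bis(benzyloxy)phenol
Product: 5 1,3-bis(benzyloxy)-5-{[3,4-bis(benzyloxy)phenyl](methoxy)methoxy}benzene (racemic mixed O-aryl O-methyl acetal)
Conditions: 4, NaH (1.1 equiv), THF, 0 °C; then 3, −20 to 0 °C; chromatography on Et3N-deactivated silica
Reagents that add atoms: none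
Why: Williamson-type O-alkylation of the sodium phenoxide by the α-chloro ether (the reaction type of MOM protection of a phenol) should give the mixed acetal under basic conditions that disfavour C-alkylation of the phloroglucinol ring; the acetal centre is racemic and is destroyed in step 4.

Step 4
Reactants: 5 racemic mixed O-aryl O-methyl acetal; 6 2,2-dimethyl-1,3-dioxole
Product: 9 (2R,3S,4R)-5,7,3',4'-tetra-O-benzylflavan-3,4-diol 3,4-O-isopropylidene acetal (all-cis), via O-aryl oxocarbenium ion 7 (not isolated), via dioxolanylium ion 8 (not isolated)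
Conditions: 6 (3 equiv), chiral imidodiphosphorimidate Brønsted acid (IDPi, BINOL-derived, N-triflyl, 5 mol %), 5 Å molecular sieves, toluene (0.02 M), −60 °C; Et3N quench
Reagents that add atoms: none
Why: Proposed new method: the confined chiral acid protonates the more basic methoxy oxygen of 5, methanol leaves, and the (E)-O-aryl oxocarbenium ion 7 (the cationic 2-oxadiene C4a=C8a–O1=C2) forms as a contact ion pair with the chiral anion; one of the two equivalent oxygen-bearing alkene carbons of 6 attacks C2 (bond C2–C3) to give the dioxolanylium ion 8, whose C4 is captured by the ortho carbon C4a of ring A (bond C4–C4a), and rearomatisation returns the proton to the catalyst. The closest known reaction type is the oxa-Povarov reaction (Lewis-acid-mediated formal inverse-electron-demand [4+2] cycloaddition of aryl alkyl mixed acetals with alkenes to chromans), and the asymmetric precedent is the chiral-Brønsted-acid-catalysed Povarov reaction of N-aryl imines with enol ethers together with IDPi control of aryl oxocarbenium ion pairs; new here are catalyst control of an O-aryl oxocarbenium [4+2] and an enediol ether as the two-carbon partner. Ring C closes as a stepwise (4+2) annulation whose ring-forming event is a 6-exo-trig Friedel–Crafts attack of C4a on the C4=O+ bond, and the dioxolane remains as a cis-fused temporary ring. C2 and C3 are both created in the first C–C bond formation: the chiral anion selects the face of 7 (absolute configuration), the endo approach with the dioxole ring under the O-aryl group should give the 2,3-cis relation as in Povarov reactions of cyclic enol ethers, and C4 is forced cis to C3 by the 5/6 ring fusion and is erased later. The step needs ionisation to the O-aryl and not the O-methyl oxocarbenium ion (preferential activation of the alkyl oxygen, reversibility of the other path) and capture of 7 by the alkene and not by an arene (excess of the more nucleophilic 6, dilution, low temperature). No regiochemical choice arises, because 6 is symmetric with oxygen on both carbons and both ortho positions of the 3,5-bis(benzyloxy)phenoxy ring are equivalent.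

Step 5
Reactants: 9 all-cis acetonide
Product: 10 (2R,3R,4S)-5,7-bis(benzyloxy)-2-[3,4-bis(benzyloxy)phenyl]-4-(2-ethoxyethoxy)chroman-3-ol
Conditions: 2-ethoxyethanol (20 equiv), CSA (5 mol %), CH2Cl2, 0 °C; Et3N quench
Reagents that add atoms: 2-ethoxyethanol CCOCCO
Why: Acid-catalysed transacetalisation should ionise the benzylic C4–O bond (ortho/para to three ring oxygens), the hemiketal residue on O3 collapses to acetone and the free 3-OH, and the alcohol adds to the C4 cation anti to the C3 oxygen; the C4 configuration does not matter because this centre is ionised again later.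

Step 6
Reactants: 10 4-(2-ethoxyethoxy) flavan-3-ol
Product: 11 (2R,3R)-5,7-bis(benzyloxy)-2-[3,4-bis(benzyloxy)phenyl]chroman-3-ol (5,7,3',4'-tetra-O-benzyl-(−)-epicatechin)
Conditions: Et3SiH (10 equiv), BF3·OEt2 (0.2 equiv), CH2Cl2, −78 to −40 °C, slow addition of 10
Reagents that add atoms: none
Why: Ionic hydrogenation: the Lewis acid regenerates the C4 benzylic cation and the silane reduces it to the C4 methylene of the terminal unit without touching C2 or C3, while slow addition into excess silane keeps the cation from alkylating the product.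

Step 7
Reactants: 11 tetra-O-benzyl-(−)-epicatechin (nucleophile); 10 4-(2-ethoxyethoxy) flavan-3-ol (electrophile)
Product: 12 octa-O-benzyl epicatechin-(4β→8)-epicatechin (benzylated dimer)
Conditions: 11 (4 equiv), TMSOTf (0.2 equiv), CH2Cl2, −78 °C; Et3N quench; excess 11 recovered
Reagents that add atoms: none
Why: Lewis-acid-mediated Friedel–Crafts flavan coupling (the biomimetic C4 cation alkylation used for procyanidins) should let C8 of 11 attack the C4 cation of 10 anti to the C3 hydroxyl and C2 aryl group, which sets the 3,4-trans (4R) interflavan centre by substrate control, with C8 preferred over C6.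

Step 8
Reactants: 12 benzylated dimer (nucleophile); 10 4-(2-ethoxyethoxy) flavan-3-ol (electrophile)
Product: 13 dodeca-O-benzyl epicatechin-(4β→8)-epicatechin-(4β→8)-epicatechin (benzylated trimer)
Conditions: 12 (3 equiv), TMSOTf (0.2 equiv), CH2Cl2, −78 °C; Et3N quench; excess 12 recovered
Reagents that add atoms: none
Why: The same Friedel–Crafts chain extension should take place at the only free C8, that of the upper unit of 12, and the new C4 centre is again set 4β, trans to the neighbouring C3 oxygen.

Step 9
Reactants: 13 benzylated trimer (nucleophile); 10 4-(2-ethoxyethoxy) flavan-3-ol (electrophile)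
Product: 14 hexadeca-O-benzyl epicatechin-(4β→8)-epicatechin-(4β→8)-epicatechin-(4β→8)-epicatechin (benzylated tetramer)
Conditions: 13 (2 equiv), TMSOTf (0.2 equiv), CH2Cl2, −78 °C; Et3N quench; excess 13 recovered
Reagents that add atoms: none
Why: A third Friedel–Crafts chain extension at the free C8 of the top unit of 13 should give the all-(4β→8) tetramer, with the new C4 centre set trans to its C3 oxygen by the same substrate control.

Step 10
Reactants: 14 benzylated tetramer
Product: 15 epicatechin-(4β→8)-epicatechin-(4β→8)-epicatechin-(4β→8)-epicatechin (the target tetramer)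
Conditions: H2 (1 atm), Pd(OH)2/C, THF/MeOH/H2O, rt
Reagents that add atoms: none
Why: Hydrogenolysis of the sixteen benzyl ethers should free the polyphenol without cleaving the interflavan bonds or changing any stereocentre.

**Compound list**
1 | 3,4-bis(benzyloxy)benzaldehyde | O=Cc1ccc(OCc2ccccc2)c(OCc2ccccc2)c1 | starting material
2 | 1,2-bis(benzyloxy)-4-(dimethoxymethyl)benzene | COC(OC)c1ccc(OCc2ccccc2)c(OCc2ccccc2)c1 | intermediate
3 | 1,2-bis(benzyloxy)-4-[chloro(methoxy)methyl]benzene (racemic) | COC(Cl)c1ccc(OCc2ccccc2)c(OCc2ccccc2)c1 | intermediate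
4 | 3,5-bis(benzyloxy)phenol | Oc1cc(OCc2ccccc2)cc(OCc2ccccc2)c1 | starting material
5 | 1,3-bis(benzyloxy)-5-{[3,4-bis(benzyloxy)phenyl](methoxy)methoxy}benzene (racemic) | COC(Oc1cc(OCc2ccccc2)cc(OCc2ccccc2)c1)c1ccc(OCc2ccccc2)c(OCc2ccccc2)c1 | intermediate
6 | 2,2-dimethyl-1,3-dioxole | CC1(C)OC=CO1 | starting material
7 | (E)-[3,4-bis(benzyloxy)benzylidene][3,5-bis(benzyloxy)phenyl]oxonium, ion pair with the catalyst anion | c1ccccc1COc1ccc(/C=[O+]/c2cc(OCc3ccccc3)cc(OCc3ccccc3)c2)cc1OCc1ccccc1 | intermediate (not isolated)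
8 | 2,2-dimethyl-1,3-dioxolan-4-ylium ion carrying at C5 the (R)-[3,4-bis(benzyloxy)phenyl][3,5-bis(benzyloxy)phenoxy]methyl group (flavan numbering 2R,3S) | c1ccccc1COc1cc(OCc2ccccc2)cc(O[C@H](c2ccc(OCc3ccccc3)c(OCc3ccccc3)c2)[C@@H]2OC(C)(C)[O+]=C2)c1 | intermediate (not isolated)
9 | (2R,3S,4R)-5,7,3',4'-tetra-O-benzylflavan-3,4-diol 3,4-O-isopropylidene acetal (all-cis; H-2, H-3 and H-4 on one face) | c1ccccc1COc1cc(OCc2ccccc2)c2c(c1)O[C@H](c1ccc(OCc3ccccc3)c(OCc3ccccc3)c1)[C@@H]1OC(C)(C)O[C@H]21 | intermediate
10 | (2R,3R,4S)-5,7-bis(benzyloxy)-2-[3,4-bis(benzyloxy)phenyl]-4-(2-ethoxyethoxy)chroman-3-ol | c1ccccc1COc1cc(OCc2ccccc2)c2c(c1)O[C@H](c1ccc(OCc3ccccc3)c(OCc3ccccc3)c1)[C@H](O)[C@H]2OCCOCC | intermediate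
11 | (2R,3R)-5,7-bis(benzyloxy)-2-[3,4-bis(benzyloxy)phenyl]chroman-3-ol (tetra-O-benzyl-(−)-epicatechin) | c1ccccc1COc1cc(OCc2ccccc2)c2c(c1)O[C@H](c1ccc(OCc3ccccc3)c(OCc3ccccc3)c1)[C@H](O)C2 | intermediate
12 | octa-O-benzyl epicatechin-(4β→8)-epicatechin (benzylated dimer) | c1ccccc1COc1cc(OCc2ccccc2)c2c(c1)O[C@H](c1ccc(OCc3ccccc3)c(OCc3ccccc3)c1)[C@H](O)[C@H]2c1c(OCc2ccccc2)cc(OCc2ccccc2)c2c1O[C@H](c1ccc(OCc3ccccc3)c(OCc3ccccc3)c1)[C@H](O)C2 | intermediate
13 | dodeca-O-benzyl epicatechin-(4β→8)-epicatechin-(4β→8)-epicatechin (benzylated trimer) | c1ccccc1COc1cc(OCc2ccccc2)c2c(c1)O[C@H](c1ccc(OCc3ccccc3)c(OCc3ccccc3)c1)[C@H](O)[C@H]2c1c(OCc2ccccc2)cc(OCc2ccccc2)c2c1O[C@H](c1ccc(OCc3ccccc3)c(OCc3ccccc3)c1)[C@H](O)[C@H]2c1c(OCc2ccccc2)cc(OCc2ccccc2)c2c1O[C@H](c1ccc(OCc3ccccc3)c(OCc3ccccc3)c1)[C@H](O)C2 | intermediate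
14 | hexadeca-O-benzyl epicatechin-(4β→8)-epicatechin-(4β→8)-epicatechin-(4β→8)-epicatechin (benzylated tetramer) | c1ccccc1COc1cc(OCc2ccccc2)c2c(c1)O[C@H](c1ccc(OCc3ccccc3)c(OCc3ccccc3)c1)[C@H](O)[C@H]2c1c(OCc2ccccc2)cc(OCc2ccccc2)c2c1O[C@H](c1ccc(OCc3ccccc3)c(OCc3ccccc3)c1)[C@H](O)[C@H]2c1c(OCc2ccccc2)cc(OCc2ccccc2)c2c1O[C@H](c1ccc(OCc3ccccc3)c(OCc3ccccc3)c1)[C@H](O)[C@H]2c1c(OCc2ccccc2)cc(OCc2ccccc2)c2c1O[C@H](c1ccc(OCc3ccccc3)c(OCc3ccccc3)c1)[C@H](O)C2 | intermediate
15 | epicatechin-(4β→8)-epicatechin-(4β→8)-epicatechin-(4β→8)-epicatechin (the target tetramer) | Oc1cc(O)c2c(c1)O[C@H](c1ccc(O)c(O)c1)[C@H](O)[C@H]2c1c(O)cc(O)c2c1O[C@H](c1ccc(O)c(O)c1)[C@H](O)[C@H]2c1c(O)cc(O)c2c1O[C@H](c1ccc(O)c(O)c1)[C@H](O)[C@H]2c1c(O)cc(O)c2c1O[C@H](c1ccc(O)c(O)c1)[C@H](O)C2 | target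

Total step count: 10. Longest linear sequence: 10 steps.

**Steps most likely to fail**

Step 4. Possible failure: poor facial or endo/exo selectivity in the ion-pair cycloaddition, or ionisation toward the O-methyl oxocarbenium ion followed by alkylation of an arene. The fallback sets out from 5 and comes back at 11, and through 11 at 10. Acetal 5 and dioxole 6 are combined with SnCl4 in CH2Cl2 at −78 °C, the achiral oxa-Povarov conditions, to give the racemic all-cis acetonide F1. This is carried through the conditions of steps 5 and 6 to the racemic 4-(2-ethoxyethoxy) flavan-3-ol F2 and then to racemic tetra-O-benzyl-epicatechin F3, with any 2,3-trans isomer carried along. Dess–Martin oxidation gives 5,7,3',4'-tetra-O-benzylflavan-3-one F4, in which C2 is epimerisable, so both diastereomers and both enantiomers converge. Asymmetric transfer hydrogenation under dynamic kinetic resolution (the RuCl(TsDPEN)(p-cymene) enantiomer that leads to the 2R series, HCO2H/Et3N) should deliver hydride anti to the 2-aryl group and give the 2,3-cis (2R,3R) alcohol 11. Compound 10 is then remade from 11 by benzylic oxidation at C4 with DDQ in the presence of 2-ethoxyethanol.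

Step 9. Possible failure: loss of chemoselectivity in the chain extension, with self-condensation of the electrophile through its own free C8 and attack at C6 positions of the trimer, leading to higher and branched oligomers. The fallback sets out from 10 and 13 and comes back at 15. Compound 10 is brominated at C8 with NBS (CH2Cl2, −20 °C) to the 8-bromo-4-(2-ethoxyethoxy) electrophile F5, whose own ring A can no longer act as the nucleophile. Equimolar TMSOTf coupling of F5 with 13 gives the 8-bromo hexadeca-O-benzyl tetramer F6. Hydrogenolysis over Pd(OH)2/C in the presence of Et3N removes the bromine together with the benzyl groups and gives 15.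

Step 3. Possible failure: C-alkylation of the electron-rich phenoxide ring by the ionised chloro ether, and hydrolysis of the labile mixed acetal during isolation. The fallback sets out from 2 and comes back at 5. Dimethyl acetal 2 is treated with TESOTf and 2,4,6-collidine in CH2Cl2 at 0 °C to give the N-[aryl(methoxy)methyl]-2,4,6-collidinium triflate F7, a non-acidic oxocarbenium equivalent. This salt is intercepted in the same flask by the sodium salt of 4 to give 5, a mixed-acetal synthesis through a pyridinium-type salt that avoids both the free chloro ether and free acid.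

Further compounds
F1 | step 4 | racemic all-cis 5,7,3',4'-tetra-O-benzylflavan-3,4-diol 3,4-O-isopropylidene acetal (relative configuration drawn) | c1ccccc1COc1cc(OCc2ccccc2)c2c(c1)O[C@H](c1ccc(OCc3ccccc3)c(OCc3ccccc3)c1)[C@@H]1OC(C)(C)O[C@H]21
F2 | step 4 | racemic 2,3-cis-3,4-trans 5,7-bis(benzyloxy)-2-[3,4-bis(benzyloxy)phenyl]-4-(2-ethoxyethoxy)chroman-3-ol (relative configuration drawn) | c1ccccc1COc1cc(OCc2ccccc2)c2c(c1)O[C@H](c1ccc(OCc3ccccc3)c(OCc3ccccc3)c1)[C@H](O)[C@H]2OCCOCC
F3 | step 4 | racemic 2,3-cis 5,7-bis(benzyloxy)-2-[3,4-bis(benzyloxy)phenyl]chroman-3-ol (relative configuration drawn) | c1ccccc1COc1cc(OCc2ccccc2)c2c(c1)O[C@H](c1ccc(OCc3ccccc3)c(OCc3ccccc3)c1)[C@H](O)C2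
F4 | step 4 | 5,7-bis(benzyloxy)-2-[3,4-bis(benzyloxy)phenyl]chroman-3-one (racemic, C2 labile) | c1ccccc1COc1cc(OCc2ccccc2)c2c(c1)OC(c1ccc(OCc3ccccc3)c(OCc3ccccc3)c1)C(=O)C2
F5 | step 9 | (2R,3R,4S)-5,7-bis(benzyloxy)-2-[3,4-bis(benzyloxy)phenyl]-8-bromo-4-(2-ethoxyethoxy)chroman-3-ol | c1ccccc1COc1cc(OCc2ccccc2)c2c(c1Br)O[C@H](c1ccc(OCc3ccccc3)c(OCc3ccccc3)c1)[C@H](O)[C@H]2OCCOCC
F6 | step 9 | 8-bromo hexadeca-O-benzyl epicatechin-(4β→8) tetramer (bromine on C8 of the top unit) | c1ccccc1COc1cc(OCc2ccccc2)c2c(c1Br)O[C@H](c1ccc(OCc3ccccc3)c(OCc3ccccc3)c1)[C@H](O)[C@H]2c1c(OCc2ccccc2)cc(OCc2ccccc2)c2c1O[C@H](c1ccc(OCc3ccccc3)c(OCc3ccccc3)c1)[C@H](O)[C@H]2c1c(OCc2ccccc2)cc(OCc2ccccc2)c2c1O[C@H](c1ccc(OCc3ccccc3)c(OCc3ccccc3)c1)[C@H](O)[C@H]2c1c(OCc2ccccc2)cc(OCc2ccccc2)c2c1O[C@H](c1ccc(OCc3ccccc3)c(OCc3ccccc3)c1)[C@H](O)C2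
F7 | step 3 | 1-{[3,4-bis(benzyloxy)phenyl](methoxy)methyl}-2,4,6-trimethylpyridinium triflate (racemic) | COC(c1ccc(OCc2ccccc2)c(OCc2ccccc2)c1)[n+]1c(C)cc(C)cc1C.[O-]S(=O)(=O)C(F)(F)F
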